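Ring B, the hexasubstituted arene fused to the lactol lactone, carries its phenol oxygen (on the carbon next to the lactone-carbonyl carbon) and its diaryl-ether oxygen para to each other. This hydroquinone pattern is disconnected to a squarate-derived 4-(4H-1,3-dioxin-6-yl)-4-silyloxycyclobutenone whose C2 and C3 already hold the future lactone-carbonyl and lactol carbons. Heating opens the four-membered ring to a dienylketene that closes, ketene carbon to dioxin C5, giving the benzodioxin hydroquinone mono-silyl ether with all six ring-B substituents placed in one operation. Ring A then enters by SNAr at the desilylated oxygen, lactonisation closes the depsidone ring, and acylative dynamic kinetic resolution fixes the lactol carbon.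

Key step: step 7

Assumption: the lactol carbon is a hemiacetal that epimerises by ring–chain tautomerism in basic or protic media, so it is fixed as the (S)-O-acyl lactol and unmasked last under neutral conditions; the enantiomer of the acyl-transfer catalyst (both are available) that gives (S) is the one used.

Step 1
Reactants: 1 tributyltin hydride; 2 benzyl chloromethyl ether
Product: 4 tributyl[(benzyloxy)methyl]stannane, via tributylstannyllithium 3 (not isolated)
Conditions: LiN(iPr)2, THF, 0 °C; then 2, −78 °C → rt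
Reagents that add atoms: none
Why: SN2 displacement of chloride from the α-chloro ether by the stannyl anion gives the α-alkoxymethylstannane needed for tin–lithium exchange.

Step 2
Reactants: 4 tributyl[(benzyloxy)methyl]stannane; 5 diisopropyl squarate
Product: 8 3-[(benzyloxy)methyl]-4-isopropoxycyclobut-3-ene-1,2-dione, via [(benzyloxy)methyl]lithium 6 (not isolated), via lithium cyclobutenolate adduct 7 (not isolated)
Conditions: n-BuLi, THF, −78 °C; add to 5, −78 °C; (CF3CO)2O, −78 °C; aq. NaHCO3
Reagents that add atoms: water, O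
Why: Tin–lithium exchange gives the α-alkoxy organolithium, which adds 1,2 to a squarate carbonyl; trifluoroacetylation of the tertiary alkoxide lets the vinylogous ester ionise and lose isopropanol on aqueous work-up, a net 1,3-carbonyl transposition.

Step 3
Reactants: 9 1,3-dioxan-5-ol
Product: 10 1,3-dioxan-5-yl 4-methylbenzenesulfonate
Conditions: TsCl, pyridine, 0 °C → rt
Reagents that add atoms: 4-methylbenzenesulfonyl chloride, Cc1ccc(cc1)S(Cl)(=O)=O
Why: Sulfonylation of the secondary alcohol installs the leaving group for elimination.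

Step 4
Reactants: 10 1,3-dioxan-5-yl 4-methylbenzenesulfonate
Product: 11 4H-1,3-dioxin
Conditions: KOtBu, DMSO, 50 °C, product distilled out
Reagents that add atoms: none
Why: E2 elimination by a hindered base removes a hydrogen from either of the two equivalent O–CH2 carbons and gives a single cyclic enol ether.

Step 5
Reactants: 11 4H-1,3-dioxin; 8 3-[(benzyloxy)methyl]-4-isopropoxycyclobut-3-ene-1,2-dione
Product: 14 2-[(benzyloxy)methyl]-4-[(tert-butyldimethylsilyl)oxy]-4-(4H-1,3-dioxin-6-yl)-3-isopropoxycyclobut-2-en-1-one (racemic), via 6-lithio-4H-1,3-dioxin 12 (not isolated), via lithium cyclobutenolate adduct 13 (not isolated)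
Conditions: s-BuLi, THF, −78 °C; 8, −78 °C; TBSOTf, −78 → −20 °C
Reagents that add atoms: tert-butyldimethylsilyl trifluoromethanesulfonate, CC(C)(C)[Si](C)(C)OS(=O)(=O)C(F)(F)F
Why: α-Lithiation of the enol ether at C6 and 1,2-addition to the ketone-like carbonyl (the one flanked by the isopropoxy-bearing carbon; the other is a vinylogous ester) fix the regiochemistry, and in-flask O-silylation blocks later ketene trapping; the new quaternary centre is racemic and is erased in step 7.

Step 6
Reactants: 15 1,3-dithiane; 14 2-[(benzyloxy)methyl]-4-[(tert-butyldimethylsilyl)oxy]-4-(4H-1,3-dioxin-6-yl)-3-isopropoxycyclobut-2-en-1-one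
Product: 18 2-[(benzyloxy)methyl]-4-[(tert-butyldimethylsilyl)oxy]-4-(4H-1,3-dioxin-6-yl)-3-(1,3-dithian-2-yl)cyclobut-2-en-1-one (racemic), via 2-lithio-1,3-dithiane 16 (not isolated), via lithium cyclobutenolate adduct 17 (not isolated)
Conditions: n-BuLi, THF, −30 °C; 14, −78 °C; (CF3CO)2O (1.1 equiv), −78 °C; aq. NaHCO3
Reagents that add atoms: water, O
Why: Corey–Seebach dithiane anion adds 1,2 to the remaining carbonyl, and trifluoroacetylation then hydrolysis transposes the carbonyl with loss of isopropanol (Stork–Danheiser-type sequence), placing the masked formyl carbon at C3; direct addition–elimination at C3 would give the same product.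

Step 7
Reactants: 18 2-[(benzyloxy)methyl]-4-[(tert-butyldimethylsilyl)oxy]-4-(4H-1,3-dioxin-6-yl)-3-(1,3-dithian-2-yl)cyclobut-2-en-1-one
Product: 21 6-[(benzyloxy)methyl]-8-[(tert-butyldimethylsilyl)oxy]-7-(1,3-dithian-2-yl)-4H-1,3-benzodioxin-5-ol, via dienylketene 19 (not isolated), via cyclohexadienone 20 (not isolated)
Conditions: toluene (0.02 M, degassed), 100 °C, argon
Reagents that add atoms: none
Why: Thermal conrotatory four-electron opening of the cyclobutenone breaks the C1–C4 bond, the silyloxy donor rotating outward (torquoselectivity) so that the dioxinyl group lies cis to the ketene in dienylketene 19. Disrotatory six-electron electrocyclisation (6-endo closure of the hexatriene, ketene carbon to dioxin C5) forms the carbocyclic six-membered ring as dienone 20, and enolisation of its ring-fusion hydrogen gives the arene. This is the Moore rearrangement, the closest precedents being 4-alkenyl-4-silyloxycyclobutenones that give mono-silylated hydroquinones. No stereocentre is formed and the one in 18 is destroyed. The step needs ring opening to outrun retro-hetero-Diels–Alder loss of formaldehyde from the dioxin, which the unsubstituted acetal carbon (slow cycloreversion) and the low opening temperature of an oxy-substituted alkenylcyclobutenone should secure; the silyl group on the C4 oxygen blocks lactone formation from the ketene and leaves exactly one free phenol.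

Step 8
Reactants: 21 6-[(benzyloxy)methyl]-8-[(tert-butyldimethylsilyl)oxy]-7-(1,3-dithian-2-yl)-4H-1,3-benzodioxin-5-ol
Product: 22 6-[(benzyloxy)methyl]-8-[(tert-butyldimethylsilyl)oxy]-7-(dimethoxymethyl)-4H-1,3-benzodioxin-5-ol
Conditions: Hg(ClO4)2, CaCO3, MeOH/CH2Cl2, 0 °C
Reagents that add atoms: methanol, CO
Why: Thiophilic divalent mercury ionises the dithiane and methanol captures the cation (transacetalisation), exchanging the sulfur mask for a dimethyl acetal so that hydrogenolysis becomes possible; CaCO3 buffers the acid so the aryl silyl ether and methylene acetal survive.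

Step 9
Reactants: 22 6-[(benzyloxy)methyl]-8-[(tert-butyldimethylsilyl)oxy]-7-(dimethoxymethyl)-4H-1,3-benzodioxin-5-ol
Product: 23 8-[(tert-butyldimethylsilyl)oxy]-7-(dimethoxymethyl)-6-(hydroxymethyl)-4H-1,3-benzodioxin-5-ol
Conditions: H2 (1 atm), 10% Pd/C, Et3N (1 equiv), EtOAc, rt; base-washed silica
Reagents that add atoms: none
Why: Catalytic hydrogenolysis cleaves the unhindered O-benzyl bond, while the benzylic C–O bonds of the hexasubstituted ring, the acetals and the silyl ether should be retained under base-buffered conditions.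

Step 10
Reactants: 23 8-[(tert-butyldimethylsilyl)oxy]-7-(dimethoxymethyl)-6-(hydroxymethyl)-4H-1,3-benzodioxin-5-ol
Product: 24 [5-(allyloxy)-8-[(tert-butyldimethylsilyl)oxy]-7-(dimethoxymethyl)-4H-1,3-benzodioxin-6-yl]methanol
Conditions: allyl methyl carbonate, Pd(PPh3)4 (3 mol%), THF, 40 °C
Reagents that add atoms: allyl methyl carbonate, C=CCOC(=O)OC
Why: Tsuji–Trost O-allylation: the phenol, deprotonated by the methoxide released on decarboxylation, attacks the π-allyl palladium complex, whereas the aliphatic alcohol is not nucleophilic enough under these neutral conditions.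

Step 11
Reactants: 24 [5-(allyloxy)-8-[(tert-butyldimethylsilyl)oxy]-7-(dimethoxymethyl)-4H-1,3-benzodioxin-6-yl]methanol
Product: 27 racemic methoxy-lactone: 5-(allyloxy)-8-[(tert-butyldimethylsilyl)oxy]-4H-1,3-benzodioxin with a γ-lactone fused across C6–C7 (C6–C(=O)–O–CH(OMe)–C7), via benzodioxin carbaldehyde 25 (not isolated), via benzodioxin carboxylic acid 26 (not isolated)
Conditions: TEMPO (10 mol%), NaClO2, NaOCl (3 mol%), MeCN/phosphate buffer pH 6.7, 35 °C; citric acid to pH 4; then PPTS (cat.), 4 Å MS, CH2Cl2, rt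
Reagents that add atoms: sodium chlorite, [Na+].[O-]Cl=O
Why: Oxoammonium-catalysed alcohol oxidation with chlorite as terminal oxidant takes the primary alcohol through the aldehyde to the acid at near-neutral pH, which spares the acetal; mild acid then makes the carboxyl group displace one methoxy group (lactonising transacetalisation) to the racemic methyl pseudo-ester.

Step 12
Reactants: 28 4-bromo-2-fluoro-6-methylbenzoic acid
Product: 29 tert-butyl 4-bromo-2-fluoro-6-methylbenzoate
Conditions: tert-butyl 2,2,2-trichloroacetimidate, BF3·OEt2 (cat.), CH2Cl2/cyclohexane, rt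
Reagents that add atoms: tert-butyl 2,2,2-trichloroacetimidate, CC(C)(C)OC(=N)C(Cl)(Cl)Cl
Why: O-Alkylation of the acid by the tert-butyl cation from the imidate (SN1-type esterification) is insensitive to the two ortho substituents.

Step 13
Reactants: 29 tert-butyl 4-bromo-2-fluoro-6-methylbenzoate
Product: 31 tert-butyl 2-fluoro-4-hydroxy-6-methylbenzoate, via aryl pinacol boronate 30 (not isolated)
Conditions: B2pin2, Pd(dppf)Cl2 (3 mol%), KOAc, 1,4-dioxane, 90 °C; then H2O2 (30% aq.), NaOH, THF, 0 °C
Reagents that add atoms: hydrogen peroxide, OO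
Why: Miyaura borylation of the aryl bromide then oxidative C–B to C–O migration gives the phenol without touching the hindered tert-butyl ester or the C–F bond.

Step 14
Reactants: 31 tert-butyl 2-fluoro-4-hydroxy-6-methylbenzoate
Product: 32 tert-butyl 4-(allyloxy)-2-fluoro-6-methylbenzoate
Conditions: allyl bromide, K2CO3, DMF, rt
Reagents that add atoms: allyl bromide, C=CCBr
Why: Williamson etherification of the phenoxide.

Step 15
Reactants: 32 tert-butyl 4-(allyloxy)-2-fluoro-6-methylbenzoate
Product: 34 tert-butyl 4-(allyloxy)-2-fluoro-3-formyl-6-methylbenzoate, via arylmagnesium chloride 33 (not isolated)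
Conditions: TMPMgCl·LiCl, THF, 0 °C; DMF, 0 °C → rt; aq. NH4Cl
Reagents that add atoms: N,N-dimethylformamide, CN(C)C=O
Why: Directed ortho-magnesiation occurs at the only ring C–H flanked by two acidifying groups (F and O-allyl), the amide base tolerating the tert-butyl ester, and DMF formylates the aryl Grignard reagent.

Step 16
Reactants: 27 racemic methoxy-lactone silyl ether; 34 tert-butyl 4-(allyloxy)-2-fluoro-3-formyl-6-methylbenzoate
Product: 36 racemic diaryl ether: tert-butyl 4-(allyloxy)-3-formyl-6-methylbenzoate bearing at C2 the 8-oxy group of the lactone-fused benzodioxin of 27 (O–aryl in place of O–Si), via caesium phenoxide 35 (not isolated)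
Conditions: CsF, DMF, 70 °C
Reagents that add atoms: none
Why: Fluoride cleaves the aryl silyl ether and the phenoxide undergoes SNAr at the C–F bond activated by the ortho-formyl and ortho-ester groups; the future ester oxygen of ring B is still locked in the acetal, so only the correct oxygen can be arylated.

Step 17
Reactants: 36 racemic diaryl ether tert-butyl ester
Product: 37 racemic diaryl ether acid: 4-(allyloxy)-3-formyl-6-methyl-2-aryloxybenzoic acid (aryl as in 36)
Conditions: CF3CO2H/CH2Cl2 (1:4), 0 °C → rt
Reagents that add atoms: none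
Why: Acidolysis (E1 loss of isobutene) frees the ring-A acid; the methylene acetal, pseudo-ester and allyl ethers are stable to anhydrous acid.

Step 18
Reactants: 37 racemic diaryl ether acid
Product: 40 racemic hydroxy acid: 4-(allyloxy)-3-formyl-6-methyl-2-aryloxybenzoic acid whose aryl ring carries 2-hydroxy; 3-[(methoxymethoxy)methyl]; 4-allyloxy; 5,6-fused methoxy-lactone (carbonyl on C5), via bipyridinium triflate 38 (not isolated), via bis-silylated MOM ether 39 (not isolated)
Conditions: Et3SiOTf, 2,2′-bipyridyl, CH2Cl2, 0 °C → rt; MeOH; then 1 M HCl/THF, 0 °C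
Reagents that add atoms: methanol, CO
Why: Silyl triflate–bipyridyl opening of the methylene acetal: the aryl oxygen leaves as a silyl ether and the acetal carbon, held as an N-(alkoxymethyl)pyridinium salt, is transferred to methanol, so the phenol is released while the hydroxymethyl group emerges as its MOM ether; dilute acid then hydrolyses the aryl silyl ether and silyl ester.

Step 19
Reactants: 40 racemic hydroxy acid
Product: 41 racemic protected depsidone: the target with allyl ethers on both phenols; a MOM ether on the hydroxymethyl group; OMe in place of the lactol OH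
Conditions: DCC, DMAP (cat.), CH2Cl2 (0.003 M), rt
Reagents that add atoms: none
Why: Steglich-type intramolecular esterification closes the seven-membered depsidone lactone on the only free hydroxyl group.

Step 20
Reactants: 41 racemic protected depsidone
Product: 42 racemic lactol: the target as its bis(allyl) phenol ether
Conditions: 3 M HCl (aq.)/THF (1:3), 45 °C
Reagents that add atoms: water, O
Why: Acid-catalysed hydrolysis of both acetals (pseudo-ester to lactol, MOM ether to alcohol); the aryl ester, allyl ethers and aldehyde are stable to aqueous acid.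

Step 21
Reactants: 42 racemic lactol bis(allyl) ether
Product: 43 (S)-lactol propionate of the bis(allyl) ether with the hydroxymethyl group also propionylated
Conditions: (R)-BTM (10 mol%), (EtCO)2O (3 equiv), iPr2NEt, CHCl3, −20 °C
Reagents that add atoms: propionic anhydride, CCC(=O)OC(=O)CC
Why: Acylative dynamic kinetic resolution: the amine base interconverts the lactol enantiomers through the open formyl carboxylate while the chiral N-acyl isothiouronium ion acylates one of them, setting the (S) lactol carbon under catalyst control; the primary alcohol is esterified as well.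

Step 22
Reactants: 43 (S)-bis(propionate) bis(allyl) ether
Product: 44 (S)-bis(propionate) of the target (lactol oxygen and CH2O acylated; both phenols free)
Conditions: Pd(PPh3)4 (5 mol%), p-TolSO2H, CH2Cl2, rt
Reagents that add atoms: none
Why: Zerovalent palladium ionises the aryl allyl ethers (phenoxides ortho to carbonyl groups are good leaving groups) and the sulfinic acid traps the π-allyl complex as the sulfone and protonates the phenols, which leaves the acyloxy lactone untouched.

Step 23
Reactants: 44 (S)-bis(propionate) of the target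
Product: 45 target depsidone with (S)-configured lactol carbon
Conditions: immobilised Candida antarctica lipase B, n-BuOH, MTBE, 30 °C; filter; crystallise below 0 °C
Reagents that add atoms: none
Why: Lipase-catalysed transesterification to butanol cleaves both esters at the acyl–oxygen bond under neutral aprotic conditions, so the C–O bond at the stereocentre is never broken and no base is present to open the lactol.

Compound list
1 | tributyltin hydride | CCCC[SnH](CCCC)CCCC | starting material
2 | benzyl chloromethyl ether | ClCOCc1ccccc1 | starting material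
3 | tributylstannyllithium | [Li][Sn](CCCC)(CCCC)CCCC | intermediate
4 | tributyl[(benzyloxy)methyl]stannane | CCCC[Sn](CCCC)(CCCC)COCc1ccccc1 | intermediate
5 | diisopropyl squarate (3,4-diisopropoxycyclobut-3-ene-1,2-dione) | CC(C)OC1=C(OC(C)C)C(=O)C1=O | starting material
6 | [(benzyloxy)methyl]lithium | [Li]COCc1ccccc1 | intermediate
7 | lithium 1-[(benzyloxy)methyl]-2,3-diisopropoxy-4-oxocyclobut-2-en-1-olate (racemic) | [Li]OC1(COCc2ccccc2)C(=O)C(OC(C)C)=C1OC(C)C | intermediate
8 | 3-[(benzyloxy)methyl]-4-isopropoxycyclobut-3-ene-1,2-dione | O=C1C(=O)C(OC(C)C)=C1COCc1ccccc1 | intermediate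
9 | 1,3-dioxan-5-ol | OC1COCOC1 | starting material
10 | 1,3-dioxan-5-yl 4-methylbenzenesulfonate | Cc1ccc(cc1)S(=O)(=O)OC1COCOC1 | intermediate
11 | 4H-1,3-dioxin | C1=COCOC1 | intermediate
12 | 6-lithio-4H-1,3-dioxin | [Li]C1=CCOCO1 | intermediate
13 | lithium 3-[(benzyloxy)methyl]-1-(4H-1,3-dioxin-6-yl)-2-isopropoxy-4-oxocyclobut-2-en-1-olate (racemic) | [Li]OC1(C2=CCOCO2)C(=O)C(COCc2ccccc2)=C1OC(C)C | intermediate
14 | 2-[(benzyloxy)methyl]-4-[(tert-butyldimethylsilyl)oxy]-4-(4H-1,3-dioxin-6-yl)-3-isopropoxycyclobut-2-en-1-one (racemic) | CC(C)OC1=C(COCc2ccccc2)C(=O)C1(O[Si](C)(C)C(C)(C)C)C1=CCOCO1 | intermediate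
15 | 1,3-dithiane | C1CSCSC1 | starting material
16 | 2-lithio-1,3-dithiane | [Li]C1SCCCS1 | intermediate
17 | lithium 2-[(benzyloxy)methyl]-4-[(tert-butyldimethylsilyl)oxy]-4-(4H-1,3-dioxin-6-yl)-1-(1,3-dithian-2-yl)-3-isopropoxycyclobut-2-en-1-olate (diastereomer mixture, racemic) | [Li]OC1(C2SCCCS2)C(COCc2ccccc2)=C(OC(C)C)C1(O[Si](C)(C)C(C)(C)C)C1=CCOCO1 | intermediate
18 | 2-[(benzyloxy)methyl]-4-[(tert-butyldimethylsilyl)oxy]-4-(4H-1,3-dioxin-6-yl)-3-(1,3-dithian-2-yl)cyclobut-2-en-1-one (racemic) | O=C1C(COCc2ccccc2)=C(C2SCCCS2)C1(O[Si](C)(C)C(C)(C)C)C1=CCOCO1 | intermediate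
19 | (3Z)-2-[(benzyloxy)methyl]-4-[(tert-butyldimethylsilyl)oxy]-4-(4H-1,3-dioxin-6-yl)-3-(1,3-dithian-2-yl)buta-1,3-dien-1-one (dienylketene) | O=C=C(COCc1ccccc1)/C(C1SCCCS1)=C(/O[Si](C)(C)C(C)(C)C)C1=CCOCO1 | intermediate
20 | 6-[(benzyloxy)methyl]-8-[(tert-butyldimethylsilyl)oxy]-7-(1,3-dithian-2-yl)-4,4a-dihydro-1,3-benzodioxin-5-one (racemic cyclohexadienone) | O=C1C(COCc2ccccc2)=C(C2SCCCS2)C(O[Si](C)(C)C(C)(C)C)=C2OCOCC12 | intermediate
21 | 6-[(benzyloxy)methyl]-8-[(tert-butyldimethylsilyl)oxy]-7-(1,3-dithian-2-yl)-4H-1,3-benzodioxin-5-ol | Oc1c(COCc2ccccc2)c(C2SCCCS2)c(O[Si](C)(C)C(C)(C)C)c2OCOCc12 | intermediate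
22 | 6-[(benzyloxy)methyl]-8-[(tert-butyldimethylsilyl)oxy]-7-(dimethoxymethyl)-4H-1,3-benzodioxin-5-ol | Oc1c(COCc2ccccc2)c(C(OC)OC)c(O[Si](C)(C)C(C)(C)C)c2OCOCc12 | intermediate
23 | 8-[(tert-butyldimethylsilyl)oxy]-7-(dimethoxymethyl)-6-(hydroxymethyl)-4H-1,3-benzodioxin-5-ol | Oc1c(CO)c(C(OC)OC)c(O[Si](C)(C)C(C)(C)C)c2OCOCc12 | intermediate
24 | [5-(allyloxy)-8-[(tert-butyldimethylsilyl)oxy]-7-(dimethoxymethyl)-4H-1,3-benzodioxin-6-yl]methanol | C=CCOc1c(CO)c(C(OC)OC)c(O[Si](C)(C)C(C)(C)C)c2OCOCc12 | intermediate
25 | 5-(allyloxy)-8-[(tert-butyldimethylsilyl)oxy]-7-(dimethoxymethyl)-4H-1,3-benzodioxine-6-carbaldehyde | C=CCOc1c(C=O)c(C(OC)OC)c(O[Si](C)(C)C(C)(C)C)c2OCOCc12 | intermediate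
26 | 5-(allyloxy)-8-[(tert-butyldimethylsilyl)oxy]-7-(dimethoxymethyl)-4H-1,3-benzodioxine-6-carboxylic acid | C=CCOc1c(C(=O)O)c(C(OC)OC)c(O[Si](C)(C)C(C)(C)C)c2OCOCc12 | intermediate
27 | racemic methoxy-lactone (methyl pseudo-ester): 5-(allyloxy)-8-[(tert-butyldimethylsilyl)oxy]-4H-1,3-benzodioxin with a γ-lactone fused across C6–C7, C6–C(=O)–O–CH(OMe)–C7 | C=CCOc1c2COCOc2c(O[Si](C)(C)C(C)(C)C)c2C(OC)OC(=O)c12 | intermediate
28 | 4-bromo-2-fluoro-6-methylbenzoic acid | Cc1cc(Br)cc(F)c1C(=O)O | starting material
29 | tert-butyl 4-bromo-2-fluoro-6-methylbenzoate | Cc1cc(Br)cc(F)c1C(=O)OC(C)(C)C | intermediate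
30 | tert-butyl 2-fluoro-6-methyl-4-(4,4,5,5-tetramethyl-1,3,2-dioxaborolan-2-yl)benzoate | Cc1cc(B2OC(C)(C)C(C)(C)O2)cc(F)c1C(=O)OC(C)(C)C | intermediate
31 | tert-butyl 2-fluoro-4-hydroxy-6-methylbenzoate | Cc1cc(O)cc(F)c1C(=O)OC(C)(C)C | intermediate
32 | tert-butyl 4-(allyloxy)-2-fluoro-6-methylbenzoate | Cc1cc(OCC=C)cc(F)c1C(=O)OC(C)(C)C | intermediate
33 | [6-(allyloxy)-3-(tert-butoxycarbonyl)-2-fluoro-4-methylphenyl]magnesium chloride (LiCl complex) | Cc1cc(OCC=C)c([Mg]Cl)c(F)c1C(=O)OC(C)(C)C | intermediate
34 | tert-butyl 4-(allyloxy)-2-fluoro-3-formyl-6-methylbenzoate | Cc1cc(OCC=C)c(C=O)c(F)c1C(=O)OC(C)(C)C | intermediate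
35 | caesium phenoxide of 27 (silyl group removed) | C=CCOc1c2COCOc2c([O-])c2C(OC)OC(=O)c12.[Cs+] | intermediate
36 | racemic diaryl ether: tert-butyl 4-(allyloxy)-3-formyl-6-methylbenzoate bearing at C2 the 8-oxy group of the lactone-fused benzodioxin of 27 | Cc1cc(OCC=C)c(C=O)c(Oc2c3OCOCc3c(OCC=C)c3C(=O)OC(OC)c23)c1C(=O)OC(C)(C)C | intermediate
37 | racemic diaryl ether acid (36 with CO2H in place of the tert-butyl ester) | Cc1cc(OCC=C)c(C=O)c(Oc2c3OCOCc3c(OCC=C)c3C(=O)OC(OC)c23)c1C(=O)O | intermediate
38 | racemic bipyridinium triflate: ring-B aryl oxygen as triethylsilyl ether, CH2–O–CH2–N+(2,2′-bipyridinium), acid as triethylsilyl ester | Cc1cc(OCC=C)c(C=O)c(Oc2c(O[Si](CC)(CC)CC)c(COC[n+]3ccccc3-c3ccccn3)c(OCC=C)c3C(=O)OC(OC)c23)c1C(=O)O[Si](CC)(CC)CC.[O-]S(=O)(=O)C(F)(F)F | intermediate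
39 | racemic bis-silylated MOM ether: aryl triethylsilyl ether, triethylsilyl ester, (methoxymethoxy)methyl group | Cc1cc(OCC=C)c(C=O)c(Oc2c(O[Si](CC)(CC)CC)c(COCOC)c(OCC=C)c3C(=O)OC(OC)c23)c1C(=O)O[Si](CC)(CC)CC | intermediate
40 | racemic hydroxy acid: 4-(allyloxy)-3-formyl-6-methyl-2-aryloxybenzoic acid, aryl = 2-hydroxy-3-[(methoxymethoxy)methyl]-4-(allyloxy)phenyl with methoxy-lactone fused at C5–C6 (carbonyl on C5) | Cc1cc(OCC=C)c(C=O)c(Oc2c(O)c(COCOC)c(OCC=C)c3C(=O)OC(OC)c23)c1C(=O)O | intermediate
41 | racemic protected depsidone: target with both phenols as allyl ethers, hydroxymethyl as MOM ether, OMe in place of lactol OH | Cc1cc(OCC=C)c(C=O)c2c1C(=O)Oc1c(COCOC)c(OCC=C)c3c(c1O2)C(OC)OC3=O | intermediate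
42 | racemic lactol: target as its bis(allyl) phenol ether | Cc1cc(OCC=C)c(C=O)c2c1C(=O)Oc1c(CO)c(OCC=C)c3c(c1O2)C(O)OC3=O | intermediate
43 | (S)-lactol propionate of the bis(allyl) ether, hydroxymethyl group also propionylated | Cc1cc(OCC=C)c(C=O)c2c1C(=O)Oc1c(COC(=O)CC)c(OCC=C)c3c(c1O2)[C@@H](OC(=O)CC)OC3=O | intermediate
44 | (S)-bis(propionate) of the target (lactol O and CH2O acylated, phenols free) | Cc1cc(O)c(C=O)c2c1C(=O)Oc1c(COC(=O)CC)c(O)c3c(c1O2)[C@@H](OC(=O)CC)OC3=O | intermediate
45 | target depsidone, (S) at the lactol carbon | Cc1cc(O)c(C=O)c2c1C(=O)Oc1c(CO)c(O)c3c(c1O2)[C@@H](O)OC3=O | target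

Total step count: 23. Longest linear sequence: 17 steps (1, 2, 5–11, 16–23).

Steps most likely to fail

Step 7. On heating, cycloreversion of the dioxin ring with loss of formaldehyde, or interception of the ketene before six-electron closure, may compete with arene formation. The fallback builds the same ring from an allene instead of the cyclic enol ether and sets out from 8. Commercial 3-(methoxymethoxy)prop-1-yne is isomerised with KOtBu to 1-(methoxymethoxy)propa-1,2-diene F1, which n-BuLi converts into 1-lithio-1-(methoxymethoxy)propa-1,2-diene F2. Addition to 8 and silylation with TBSOTf would give the 4-allenyl-4-silyloxycyclobutenone F3, and 2-lithio-1,3-dithiane followed by (CF3CO)2O the 3-dithianyl cyclobutenone F4. Gentle heating of F4 in wet THF/toluene opens the ring; the ketene closes onto the central allene carbon to the ortho-quinone methide F5, which adds water to give the hydroxymethyl phenol F6. PPTS then closes the MOM ether onto the neighbouring hydroxymethyl group with loss of methanol, coming back to the route at 21.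

Step 18. On this crowded, polyfunctional acid the acetal opening may be incomplete or unselective, or the silyl triflate may attack the pseudo-ester. The fallback sets out from 37: classical hydrolysis (6 M HCl, 1,4-dioxane, 80 °C) would cleave the methylene acetal and the pseudo-ester together to the triol acid F7. Carbodiimide lactonisation at high dilution, relying on the kinetic preference for the seven-membered phenolic lactone over the eight- and nine-membered alternatives, would then come back to the route at 42, one step shorter.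

Step 23. Enzymatic turnover on the crowded diester may be slow, the lipase may prefer the other enantiomer, or the freed hemiacetal may lose configuration while the primary ester is still being cleaved. The fallback replaces the enzyme by a chemically assisted cleavage and sets out from 42. The dynamic kinetic resolution is run with chloroacetic anhydride to give the bis(chloroacetate) F8 (same spatial arrangement, descriptor R because of the chlorine), and deallylation as in step 22 gives the diphenol F9. Thiourea in THF/EtOH at room temperature then removes both chloroacetyl groups by S-alkylation and cyclisation under essentially neutral conditions, coming back to the route at 45.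

Further compounds
F1 | step 7 | 1-(methoxymethoxy)propa-1,2-diene | C=C=COCOC
F2 | step 7 | 1-lithio-1-(methoxymethoxy)propa-1,2-diene | [Li]C(OCOC)=C=C
F3 | step 7 | 2-[(benzyloxy)methyl]-4-[(tert-butyldimethylsilyl)oxy]-3-isopropoxy-4-[1-(methoxymethoxy)propa-1,2-dien-1-yl]cyclobut-2-en-1-one (racemic) | CC(C)OC1=C(COCc2ccccc2)C(=O)C1(O[Si](C)(C)C(C)(C)C)C(OCOC)=C=C
F4 | step 7 | 2-[(benzyloxy)methyl]-4-[(tert-butyldimethylsilyl)oxy]-3-(1,3-dithian-2-yl)-4-[1-(methoxymethoxy)propa-1,2-dien-1-yl]cyclobut-2-en-1-one (racemic) | O=C1C(COCc2ccccc2)=C(C2SCCCS2)C1(O[Si](C)(C)C(C)(C)C)C(OCOC)=C=C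
F5 | step 7 | 2-[(benzyloxy)methyl]-4-[(tert-butyldimethylsilyl)oxy]-3-(1,3-dithian-2-yl)-5-(methoxymethoxy)-6-methylidenecyclohexa-2,4-dien-1-one (ortho-quinone methide) | C=C1C(=O)C(COCc2ccccc2)=C(C2SCCCS2)C(O[Si](C)(C)C(C)(C)C)=C1OCOC
F6 | step 7 | 3-[(benzyloxy)methyl]-5-[(tert-butyldimethylsilyl)oxy]-4-(1,3-dithian-2-yl)-2-(hydroxymethyl)-6-(methoxymethoxy)phenol | OCc1c(O)c(COCc2ccccc2)c(C2SCCCS2)c(O[Si](C)(C)C(C)(C)C)c1OCOC
F7 | step 18 | racemic triol acid: 4-(allyloxy)-3-formyl-6-methyl-2-aryloxybenzoic acid, aryl = 2-hydroxy-3-(hydroxymethyl)-4-(allyloxy)phenyl with hydroxy-lactone (lactol) fused at C5–C6 | Cc1cc(OCC=C)c(C=O)c(Oc2c(O)c(CO)c(OCC=C)c3C(=O)OC(O)c23)c1C(=O)O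
F8 | step 23 | bis(chloroacetate) of the bis(allyl) ether 42, lactol carbon as in 45 (descriptor R) | Cc1cc(OCC=C)c(C=O)c2c1C(=O)Oc1c(COC(=O)CCl)c(OCC=C)c3c(c1O2)[C@@H](OC(=O)CCl)OC3=O
F9 | step 23 | bis(chloroacetate) of the target, phenols free, lactol carbon as in 45 (descriptor R) | Cc1cc(O)c(C=O)c2c1C(=O)Oc1c(COC(=O)CCl)c(O)c3c(c1O2)[C@@H](OC(=O)CCl)OC3=O
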